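**Plan**
- Retrosynthesis cuts the C11–O aryl ether (Mitsunobu), moves the C8=C12 alkene back to C8=C9 (allylic transposition), then cuts C5–C10 and C6–C7 together (intramolecular Diels–Alder) and last C1–C2 (enolate alkylation).
- Enabling feature: C8 and C9 are neighbouring ring B carbons that each carry one exocyclic carbon (C12, C11). This is the imprint of a 2,3-bis(oxymethyl)buta-1,3-diene (C7=C8–C9=C10): its cycloadduct keeps the alkene at C8=C9 inside ring B, and the C12 oxygen lets that alkene be shifted to C8=C12 with hydrogen placed on C9.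
- Forward: a dienyl bromide (C1, C7–C12; 4 steps) and a quaternary keto ester carrying the (E)-vinyl sulfone (C2–C6, C14; 8 steps) are joined at C1–C2. Heating closes ring B (cyclohexene) and ring A (tether ring) in one step, and 7 steps finish the target.
- Stereochemistry: C4 comes from double Fráter–Seebach alkylation of methyl (S)-3-hydroxybutanoate; C5 and C10 from the sulfone-endo, chair-tether transition state steered by C4; C3 from axial hydride attack on the ring A ketone; C9 from intramolecular hydrogen delivery anti to the C10 methyl.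
- C3 is carried as a ketone and C14 as an ester through the cycloaddition, so that the flat ester takes the axial site beside the developing C10 methyl; hydride reduction afterwards restores both oxygens.

Key step: step 14

Remark: drimane numbering is used throughout (ring A = C1–C5, C10; ring B = C5–C10; C11 on C9; C12 on C8; C13 = methyl on C4; C14 = oxygenated carbon on C4; C15 = methyl on C10).

Step 1
Reactants: 1 2-bromoprop-2-en-1-ol
Product: 2 [(2-bromoprop-2-en-1-yl)oxy](tert-butyl)dimethylsilane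
Conditions: TBSCl, imidazole, CH2Cl2, 0 °C → rt
Reagents that add atoms: tert-butyldimethylsilyl chloride, CC(C)(C)[Si](C)(C)Cl
Why: Silyl ether formation on a primary allylic alcohol masks the future C12 oxygen with a group that should survive the organomagnesium, enolate and thermal steps and is removed later by fluoride.

Step 2
Reactants: 2 [(2-bromoprop-2-en-1-yl)oxy](tert-butyl)dimethylsilane; 3 prop-2-yn-1-ol
Product: 4 4-({[tert-butyl(dimethyl)silyl]oxy}methyl)pent-4-en-2-yn-1-ol
Conditions: PdCl2(PPh3)2 (3 mol %), CuI (6 mol %), Et3N, THF, 50 °C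
Reagents that add atoms: none
Why: Sonogashira coupling of a 1,1-disubstituted vinyl bromide with a terminal alkyne joins C8 to C9 and keeps the free propargylic hydroxyl that directs the next step.

Step 3
Reactants: 4 4-({[tert-butyl(dimethyl)silyl]oxy}methyl)pent-4-en-2-yn-1-ol
Product: 6 (2Z)-3-[(benzyloxy)methyl]-4-({[tert-butyl(dimethyl)silyl]oxy}methyl)-2-methylpenta-2,4-dien-1-ol, via alkenylmagnesium chelate 5 (not isolated)
Conditions: MeMgBr (4 equiv), CuI (10 mol %), THF, −10 °C → rt; then BnOCH2Cl, −20 °C → rt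
Reagents that add atoms: methylmagnesium bromide, C[Mg]Br; benzyl chloromethyl ether, ClCOCc1ccccc1
Why: Copper-catalysed anti-carbomagnesiation of a propargylic alcohol places methyl on the alkyne carbon next to the carbinol (C10) and magnesium on C9 cis to the alkoxide in a five-membered chelate, so alkylation of the C–Mg bond with the chloromethyl ether should fix C11 cis to C1 and the methyl cis to C8.

Step 4
Reactants: 6 (2Z)-3-[(benzyloxy)methyl]-4-({[tert-butyl(dimethyl)silyl]oxy}methyl)-2-methylpenta-2,4-dien-1-ol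
Product: 7 (2Z)-3-[(benzyloxy)methyl]-1-bromo-4-({[tert-butyl(dimethyl)silyl]oxy}methyl)-2-methylpenta-2,4-diene
Conditions: CBr4, PPh3, CH2Cl2, 0 °C
Reagents that add atoms: carbon tetrabromide, BrC(Br)(Br)Br
Why: Appel bromination converts the primary allylic alcohol into the bromide by SN2 displacement of the oxyphosphonium under near-neutral conditions that should leave both ethers and the alkene geometry untouched.

Step 5
Reactants: 8 methyl (3S)-3-hydroxybutanoate
Product: 10 methyl (2S,3S)-3-hydroxy-2-methylbutanoate, via dilithiated hydroxy ester 9 (not isolated)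
Conditions: LiN(iPr)2 (2.2 equiv), THF, −78 → −20 °C; MeI, DMPU, −78 → 0 °C
Reagents that add atoms: iodomethane, CI
Why: Fráter–Seebach alkylation methylates the chelated dianion anti to the hydroxyl; the new centre is temporary and is re-enolised in step 6.

Step 6
Reactants: 10 methyl (2S,3S)-3-hydroxy-2-methylbutanoate
Product: 12 methyl (2S,3S)-2-[(benzyloxy)methyl]-3-hydroxy-2-methylbutanoate, via dilithiated methylated hydroxy ester 11 (not isolated)
Conditions: LiN(iPr)2 (2.2 equiv), THF, −78 → −15 °C; BnOCH2Cl, −78 → 0 °C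
Reagents that add atoms: benzyl chloromethyl ether, ClCOCc1ccccc1
Why: In the second Fráter–Seebach alkylation the electrophile again enters the chelated enolate on the face opposite the carbinol methyl, which sets the quaternary centre (future C4) with the benzyloxymethyl arm (future C5) anti to the hydroxyl.

Step 7
Reactants: 12 methyl (2S,3S)-2-[(benzyloxy)methyl]-3-hydroxy-2-methylbutanoate
Product: 13 methyl (2S,3S)-2-[(benzyloxy)methyl]-3-{[tert-butyl(dimethyl)silyl]oxy}-2-methylbutanoate
Conditions: TBSOTf, 2,6-lutidine, CH2Cl2, −78 → 0 °C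
Reagents that add atoms: tert-butyldimethylsilyl trifluoromethanesulfonate, CC(C)(C)[Si](C)(C)OS(=O)(=O)C(F)(F)F
Why: Silylation with the silyl triflate protects the hindered secondary alcohol so that it cannot be oxidised in step 9 or trigger retro-aldol cleavage in the base-mediated olefination of step 10.

Step 8
Reactants: 13 methyl (2S,3S)-2-[(benzyloxy)methyl]-3-{[tert-butyl(dimethyl)silyl]oxy}-2-methylbutanoate
Product: 14 methyl (2S,3S)-3-{[tert-butyl(dimethyl)silyl]oxy}-2-(hydroxymethyl)-2-methylbutanoate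
Conditions: H2 (1 atm), Pd/C, EtOAc, rt
Reagents that add atoms: none
Why: Hydrogenolysis of the benzyl ether over palladium on carbon frees the neopentyl primary alcohol without touching the silyl ether or the ester.

Step 9
Reactants: 14 methyl (2S,3S)-3-{[tert-butyl(dimethyl)silyl]oxy}-2-(hydroxymethyl)-2-methylbutanoate
Product: 15 methyl (2R,3S)-3-{[tert-butyl(dimethyl)silyl]oxy}-2-formyl-2-methylbutanoate
Conditions: Dess–Martin periodinane, CH2Cl2, rt
Reagents that add atoms: none
Why: Dess–Martin oxidation gives the non-enolisable α-formyl ester under non-aqueous conditions that should avoid deformylation.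

Step 10
Reactants: 15 methyl (2R,3S)-3-{[tert-butyl(dimethyl)silyl]oxy}-2-formyl-2-methylbutanoate; 16 diethyl [(phenylsulfonyl)methyl]phosphonate
Product: 18 methyl (2S,3S)-3-{[tert-butyl(dimethyl)silyl]oxy}-2-methyl-2-[(E)-2-(phenylsulfonyl)ethenyl]butanoate, via sodium phosphonate carbanion 17 (not isolated)
Conditions: NaH, THF, 0 °C; then 15, 0 °C → rt
Reagents that add atoms: none
Why: Horner–Wadsworth–Emmons olefination with the sulfonyl-stabilised phosphonate carbanion should give the (E)-vinyl sulfone, as is usual for stabilised phosphonates and hindered aldehydes.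

Step 11
Reactants: 18 methyl (2S,3S)-3-{[tert-butyl(dimethyl)silyl]oxy}-2-methyl-2-[(E)-2-(phenylsulfonyl)ethenyl]butanoate
Product: 19 methyl (2S,3S)-3-hydroxy-2-methyl-2-[(E)-2-(phenylsulfonyl)ethenyl]butanoate
Conditions: HF·pyridine, THF, 0 °C → rt
Reagents that add atoms: none
Why: Acidic fluoride desilylation frees the secondary alcohol without exposing the β-hydroxy ester or the vinyl sulfone to base.

Step 12
Reactants: 19 methyl (2S,3S)-3-hydroxy-2-methyl-2-[(E)-2-(phenylsulfonyl)ethenyl]butanoate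
Product: 20 methyl (2S)-2-methyl-3-oxo-2-[(E)-2-(phenylsulfonyl)ethenyl]butanoate
Conditions: Dess–Martin periodinane, CH2Cl2, rt
Reagents that add atoms: none
Why: Dess–Martin oxidation turns the carbinol, whose only task was to set C4, into a methyl ketone whose quaternary α-carbon cannot epimerise and whose methyl group (future C2) is the only enolisable position.

Step 13
Reactants: 20 methyl (2S)-2-methyl-3-oxo-2-[(E)-2-(phenylsulfonyl)ethenyl]butanoate; 7 (2Z)-3-[(benzyloxy)methyl]-1-bromo-4-({[tert-butyl(dimethyl)silyl]oxy}methyl)-2-methylpenta-2,4-diene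
Product: 22 methyl (2S,6Z)-7-[(benzyloxy)methyl]-8-({[tert-butyl(dimethyl)silyl]oxy}methyl)-2,6-dimethyl-3-oxo-2-[(E)-2-(phenylsulfonyl)ethenyl]nona-6,8-dienoate, via lithium enolate 21 (not isolated)
Conditions: LiN(SiMe3)2 (1.05 equiv), THF, −78 °C; then 7, DMPU, −78 → −20 °C
Reagents that add atoms: none
Why: Kinetic deprotonation of the methyl ketone and SN2 alkylation of the lithium enolate with the primary allylic bromide should form C1–C2, since attack at the fully substituted C9 is blocked and the hindered β-carbon of the vinyl sulfone should not react at low temperature.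

Step 14
Reactants: 22 methyl (2S,6Z)-7-[(benzyloxy)methyl]-8-({[tert-butyl(dimethyl)silyl]oxy}methyl)-2,6-dimethyl-3-oxo-2-[(E)-2-(phenylsulfonyl)ethenyl]nona-6,8-dienoate
Product: 23 methyl (4S,5S,6R,10R)-11-(benzyloxy)-12-{[tert-butyl(dimethyl)silyl]oxy}-3-oxo-6-(phenylsulfonyl)drim-8-en-14-oate
Conditions: PhMe (0.01 M), BHT (cat.), sealed tube, 180 °C
Reagents that add atoms: none
Why: A thermal, concerted but asynchronous [4+2] cycloaddition forms C5–C10 and C6–C7; the closest known reaction type is the intramolecular Diels–Alder reaction of deca-1,7,9-trienes with an (E)-vinyl sulfone dienophile. Ring B closes as the cyclohexene of the cycloaddition (alkene at C8=C9), and ring A closes as the six-membered ring spanned by the four-atom tether C1–C4 and sealed by the new C5–C10 bond. C5 and C10 should be set trans by the transition state with the sulfonyl group endo and the tether exo in a chair, so that the inside methyl of the diene becomes the angular C10 methyl anti to H5; C6 follows from the (E) dienophile geometry (sulfonyl cis to H5) and is erased later. The step needs π-facial selectivity relative to C4: in the chair tether the flat methoxycarbonyl group, smaller than methyl and dipole-opposed to the C3 carbonyl when equatorial, should take the axial site and the C4 methyl the equatorial one, which places C14 cis to the C10 methyl. Trans- over cis-fusion should be favoured because the tether-endo array would push quaternary C4 under the C9 benzyloxymethyl group. The quaternary centre next to the dienophile (Thorpe–Ingold effect) and the 2,3-disubstitution of the diene, which disfavours the s-trans conformer, should offset the hindered diene terminus.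

Step 15
Reactants: 23 methyl (4S,5S,6R,10R)-11-(benzyloxy)-12-{[tert-butyl(dimethyl)silyl]oxy}-3-oxo-6-(phenylsulfonyl)drim-8-en-14-oate
Product: 24 (3R,4R,5S,6R,10R)-11-(benzyloxy)-12-{[tert-butyl(dimethyl)silyl]oxy}-6-(phenylsulfonyl)drim-8-ene-3,14-diol
Conditions: LiAlH4, THF, 0 °C → rt
Reagents that add atoms: none
Why: In this hydride reduction the ketone should be attacked along the axial trajectory on the face away from the axial C4 ester and the C10 methyl to give the equatorial (3R) alcohol, and the ester is reduced to the C14 alcohol while sulfone, silyl ether and benzyl ether persist.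

Step 16
Reactants: 24 (3R,4R,5S,6R,10R)-11-(benzyloxy)-12-{[tert-butyl(dimethyl)silyl]oxy}-6-(phenylsulfonyl)drim-8-ene-3,14-diol
Product: 25 (3R,4R,5S,6R,10R)-11-(benzyloxy)-12-{[tert-butyl(dimethyl)silyl]oxy}-3,14-(isopropylidenedioxy)-6-(phenylsulfonyl)drim-8-ene
Conditions: Me2C(OMe)2, PPTS (cat.), CH2Cl2, rt
Reagents that add atoms: 2,2-dimethoxypropane, COC(C)(C)OC
Why: Acid-catalysed transketalisation ties the cis 1,3-diol (equatorial C3 hydroxyl, axial C14 hydroxymethyl) into an isopropylidene acetal, a routine protection for this diol pattern on a trans-decalin.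

Step 17
Reactants: 25 (3R,4R,5S,6R,10R)-11-(benzyloxy)-12-{[tert-butyl(dimethyl)silyl]oxy}-3,14-(isopropylidenedioxy)-6-(phenylsulfonyl)drim-8-ene
Product: 26 (3R,4R,5S,6R,10R)-11-(benzyloxy)-3,14-(isopropylidenedioxy)-6-(phenylsulfonyl)drim-8-en-12-ol
Conditions: Bu4NF, THF, 0 °C → rt
Reagents that add atoms: none
Why: Fluoride-mediated desilylation cleaves the only silyl ether and frees the primary allylic alcohol at C12.

Step 18
Reactants: 26 (3R,4R,5S,6R,10R)-11-(benzyloxy)-3,14-(isopropylidenedioxy)-6-(phenylsulfonyl)drim-8-en-12-ol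
Product: 29 (3R,4R,5S,6R,9R,10S)-11-(benzyloxy)-3,14-(isopropylidenedioxy)-6-(phenylsulfonyl)drim-8(12)-ene, via sulfonylhydrazine adduct 27 (not isolated), via allylic diazene 28 (not isolated)
Conditions: 2-O2NC6H4SO2NHNH2, PPh3, DEAD, THF, −30 °C → rt
Reagents that add atoms: none
Why: Reductive 1,3-transposition of an allylic alcohol: Mitsunobu displacement at C12 by the sulfonylhydrazide, loss of the sulfinic acid and retro-ene extrusion of N2 from the monoalkyl diazene should move the alkene to C8=C12 and deliver hydrogen to C9 on the face opposite the axial C10 methyl, leaving C11 equatorial (9R).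

Step 19
Reactants: 29 (3R,4R,5S,6R,9R,10S)-11-(benzyloxy)-3,14-(isopropylidenedioxy)-6-(phenylsulfonyl)drim-8(12)-ene
Product: 30 (3R,4R,5S,9R,10R)-3,14-(isopropylidenedioxy)drim-8(12)-en-11-ol
Conditions: Na, NH3(l), THF, −78 °C; then NH4Cl
Reagents that add atoms: none
Why: Dissolving-metal reduction should cleave the benzylic C–O bond and the C6–S bond in one operation, while the isolated 1,1-disubstituted alkene and the acetal are not reduced.

Step 20
Reactants: 30 (3R,4R,5S,9R,10R)-3,14-(isopropylidenedioxy)drim-8(12)-en-11-ol; 31 7-hydroxy-2H-chromen-2-one (umbelliferone)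
Product: 32 7-{[(3R,4R,5S,9R,10R)-3,14-(isopropylidenedioxy)drim-8(12)-en-11-yl]oxy}-2H-chromen-2-one
Conditions: PPh3, DIAD, THF, 0 → 40 °C
Reagents that add atoms: none
Why: In this Mitsunobu etherification the acidic phenol (pKa about 8) displaces the oxyphosphonium of the primary C11 alcohol by SN2, a step that touches no stereocentre.

Step 21
Reactants: 32 7-{[(3R,4R,5S,9R,10R)-3,14-(isopropylidenedioxy)drim-8(12)-en-11-yl]oxy}-2H-chromen-2-one
Product: 33 7-{[(3R,4R,5S,9R,10R)-3,14-dihydroxydrim-8(12)-en-11-yl]oxy}-2H-chromen-2-one (CNP0149624.1)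
Conditions: AcOH–H2O–THF (3:1:1), 40 °C
Reagents that add atoms: none
Why: Mild acid hydrolysis of the isopropylidene acetal frees the C3 and C14 hydroxyls under conditions that should spare the exocyclic alkene, the aryl ether and the coumarin lactone.

**Compound list**

1 | 2-bromoprop-2-en-1-ol | C=C(Br)CO | starting material
2 | [(2-bromoprop-2-en-1-yl)oxy](tert-butyl)dimethylsilane | C=C(Br)CO[Si](C)(C)C(C)(C)C | intermediate
3 | prop-2-yn-1-ol | C#CCO | starting material
4 | 4-({[tert-butyl(dimethyl)silyl]oxy}methyl)pent-4-en-2-yn-1-ol | OCC#CC(=C)CO[Si](C)(C)C(C)(C)C | intermediate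
5 | 4-methyl-3-[3-{[tert-butyl(dimethyl)silyl]oxy}prop-1-en-2-yl]-2,5-dihydro-1,2-oxamagnesole (alkenylmagnesium chelate) | CC1=C(C(=C)CO[Si](C)(C)C(C)(C)C)[Mg]OC1 | intermediate
6 | (2Z)-3-[(benzyloxy)methyl]-4-({[tert-butyl(dimethyl)silyl]oxy}methyl)-2-methylpenta-2,4-dien-1-ol | OC/C(C)=C(\COCc1ccccc1)C(=C)CO[Si](C)(C)C(C)(C)C | intermediate
7 | (2Z)-3-[(benzyloxy)methyl]-1-bromo-4-({[tert-butyl(dimethyl)silyl]oxy}methyl)-2-methylpenta-2,4-diene | BrC/C(C)=C(\COCc1ccccc1)C(=C)CO[Si](C)(C)C(C)(C)C | intermediate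
8 | methyl (3S)-3-hydroxybutanoate | C[C@H](O)CC(=O)OC | starting material
9 | dilithiated methyl (3S)-3-hydroxybutanoate (alkoxide ester enolate) | C[C@H](O[Li])C=C(O[Li])OC | intermediate
10 | methyl (2S,3S)-3-hydroxy-2-methylbutanoate | C[C@H](O)[C@H](C)C(=O)OC | intermediate
11 | dilithiated methyl (3S)-3-hydroxy-2-methylbutanoate (alkoxide ester enolate) | C[C@H](O[Li])C(C)=C(O[Li])OC | intermediate
12 | methyl (2S,3S)-2-[(benzyloxy)methyl]-3-hydroxy-2-methylbutanoate | C[C@H](O)[C@](C)(COCc1ccccc1)C(=O)OC | intermediate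
13 | methyl (2S,3S)-2-[(benzyloxy)methyl]-3-{[tert-butyl(dimethyl)silyl]oxy}-2-methylbutanoate | C[C@H](O[Si](C)(C)C(C)(C)C)[C@](C)(COCc1ccccc1)C(=O)OC | intermediate
14 | methyl (2S,3S)-3-{[tert-butyl(dimethyl)silyl]oxy}-2-(hydroxymethyl)-2-methylbutanoate | C[C@H](O[Si](C)(C)C(C)(C)C)[C@](C)(CO)C(=O)OC | intermediate
15 | methyl (2R,3S)-3-{[tert-butyl(dimethyl)silyl]oxy}-2-formyl-2-methylbutanoate | C[C@H](O[Si](C)(C)C(C)(C)C)[C@](C)(C=O)C(=O)OC | intermediate
16 | diethyl [(phenylsulfonyl)methyl]phosphonate | CCOP(=O)(CS(=O)(=O)c1ccccc1)OCC | starting material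
17 | sodium (diethoxyphosphoryl)(phenylsulfonyl)methanide | [Na+].CCOP(=O)(OCC)[CH-]S(=O)(=O)c1ccccc1 | intermediate
18 | methyl (2S,3S)-3-{[tert-butyl(dimethyl)silyl]oxy}-2-methyl-2-[(E)-2-(phenylsulfonyl)ethenyl]butanoate | C[C@H](O[Si](C)(C)C(C)(C)C)[C@](C)(/C=C/S(=O)(=O)c1ccccc1)C(=O)OC | intermediate
19 | methyl (2S,3S)-3-hydroxy-2-methyl-2-[(E)-2-(phenylsulfonyl)ethenyl]butanoate | C[C@H](O)[C@](C)(/C=C/S(=O)(=O)c1ccccc1)C(=O)OC | intermediate
20 | methyl (2S)-2-methyl-3-oxo-2-[(E)-2-(phenylsulfonyl)ethenyl]butanoate | CC(=O)[C@](C)(/C=C/S(=O)(=O)c1ccccc1)C(=O)OC | intermediate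
21 | lithium (3S,4E)-3-(methoxycarbonyl)-3-methyl-5-(phenylsulfonyl)penta-1,4-dien-2-olate | C=C(O[Li])[C@](C)(/C=C/S(=O)(=O)c1ccccc1)C(=O)OC | intermediate
22 | methyl (2S,6Z)-7-[(benzyloxy)methyl]-8-({[tert-butyl(dimethyl)silyl]oxy}methyl)-2,6-dimethyl-3-oxo-2-[(E)-2-(phenylsulfonyl)ethenyl]nona-6,8-dienoate | O=C(CC/C(C)=C(\COCc1ccccc1)C(=C)CO[Si](C)(C)C(C)(C)C)[C@](C)(/C=C/S(=O)(=O)c1ccccc1)C(=O)OC | intermediate
23 | methyl (4S,5S,6R,10R)-11-(benzyloxy)-12-{[tert-butyl(dimethyl)silyl]oxy}-3-oxo-6-(phenylsulfonyl)drim-8-en-14-oate (trans-fused; ester cis to the C10 methyl) | CC(C)(C)[Si](C)(C)OCC1=C(COCc2ccccc2)[C@]3(C)CCC(=O)[C@@](C)(C(=O)OC)[C@H]3[C@H](S(=O)(=O)c2ccccc2)C1 | intermediate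
24 | (3R,4R,5S,6R,10R)-11-(benzyloxy)-12-{[tert-butyl(dimethyl)silyl]oxy}-6-(phenylsulfonyl)drim-8-ene-3,14-diol | CC(C)(C)[Si](C)(C)OCC1=C(COCc2ccccc2)[C@]3(C)CC[C@@H](O)[C@@](C)(CO)[C@H]3[C@H](S(=O)(=O)c2ccccc2)C1 | intermediate
25 | (3R,4R,5S,6R,10R)-11-(benzyloxy)-12-{[tert-butyl(dimethyl)silyl]oxy}-3,14-(isopropylidenedioxy)-6-(phenylsulfonyl)drim-8-ene | CC(C)(C)[Si](C)(C)OCC1=C(COCc2ccccc2)[C@]3(C)CC[C@H]4OC(C)(C)OC[C@@]4(C)[C@H]3[C@H](S(=O)(=O)c2ccccc2)C1 | intermediate
26 | (3R,4R,5S,6R,10R)-11-(benzyloxy)-3,14-(isopropylidenedioxy)-6-(phenylsulfonyl)drim-8-en-12-ol | OCC1=C(COCc2ccccc2)[C@]3(C)CC[C@H]4OC(C)(C)OC[C@@]4(C)[C@H]3[C@H](S(=O)(=O)c2ccccc2)C1 | intermediate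
27 | 1-[(3R,4R,5S,6R,10R)-11-(benzyloxy)-3,14-(isopropylidenedioxy)-6-(phenylsulfonyl)drim-8-en-12-yl]-1-(2-nitrophenylsulfonyl)hydrazine | NN(CC1=C(COCc2ccccc2)[C@]3(C)CC[C@H]4OC(C)(C)OC[C@@]4(C)[C@H]3[C@H](S(=O)(=O)c2ccccc2)C1)S(=O)(=O)c1ccccc1[N+](=O)[O-] | intermediate
28 | [(3R,4R,5S,6R,10R)-11-(benzyloxy)-3,14-(isopropylidenedioxy)-6-(phenylsulfonyl)drim-8-en-12-yl]diazene | N=NCC1=C(COCc2ccccc2)[C@]3(C)CC[C@H]4OC(C)(C)OC[C@@]4(C)[C@H]3[C@H](S(=O)(=O)c2ccccc2)C1 | intermediate
29 | (3R,4R,5S,6R,9R,10S)-11-(benzyloxy)-3,14-(isopropylidenedioxy)-6-(phenylsulfonyl)drim-8(12)-ene | C=C1C[C@@H](S(=O)(=O)c2ccccc2)[C@@H]3[C@]4(C)COC(C)(C)O[C@@H]4CC[C@@]3(C)[C@@H]1COCc1ccccc1 | intermediate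
30 | (3R,4R,5S,9R,10R)-3,14-(isopropylidenedioxy)drim-8(12)-en-11-ol | C=C1CC[C@@H]2[C@]3(C)COC(C)(C)O[C@@H]3CC[C@@]2(C)[C@@H]1CO | intermediate
31 | 7-hydroxy-2H-chromen-2-one (umbelliferone) | O=c1ccc2ccc(O)cc2o1 | starting material
32 | 7-{[(3R,4R,5S,9R,10R)-3,14-(isopropylidenedioxy)drim-8(12)-en-11-yl]oxy}-2H-chromen-2-one | C=C1CC[C@@H]2[C@]3(C)COC(C)(C)O[C@@H]3CC[C@@]2(C)[C@@H]1COc1ccc2ccc(=O)oc2c1 | intermediate
33 | 7-{[(1R,4aS,5R,6R,8aR)-6-hydroxy-5-(hydroxymethyl)-5,8a-dimethyl-2-methylidenedecahydronaphthalen-1-yl]methoxy}-2H-chromen-2-one (CNP0149624.1) | C=C1CC[C@@H]2[C@](C)(CO)[C@H](O)CC[C@@]2(C)[C@@H]1COc1ccc2ccc(=O)oc2c1 | target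

**Step count and risks**

Total step count: 21. Longest linear sequence: 17 steps (steps 5–21, from methyl (3S)-3-hydroxybutanoate).

The three steps most likely to fail:

First, step 14. What may go wrong is insufficient discrimination between the two faces of the diene by the single C4 stereocentre, so that the C4-epimeric trans-decalin forms as well. A slow cyclisation would also let [1,5]-hydrogen shift in the (Z)-methyl diene compete. The fallback adds a second controlling centre before the cycloaddition. Setting out from 22, Corey–Bakshi–Shibata reduction of the C3 ketone ((S)-Me-CBS oxazaborolidine, catecholborane, toluene, −78 °C) should give the (3R)-hydroxy triene F1. Acetylation (Ac2O, DMAP, pyridine) gives the acetate F2, whose acetoxy group is equatorial in the desired chair tether and axial in the unwanted one. Thermolysis as in step 14 should give the cycloadduct F3. LiAlH4 then cleaves the acetate, reduces the ester and comes back to the route at diol 24.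

Second, step 3. What may go wrong is incomplete or misdirected carbomagnesiation of the conjugated enyne, or loss of the chloromethyl ether to O-alkylation of the magnesium alkoxide and to excess Grignard reagent. The fallback makes the tetrasubstituted alkene by cross-coupling of a stereodefined enol triflate. Setting out from 2, borylation (B2pin2, PdCl2(PPh3)2, PPh3, KOPh, toluene, 50 °C) gives the alkenylboronate F4. Commercial ethyl 4-(benzyloxy)-3-oxobutanoate is C-methylated (MeI, K2CO3, acetone) to the keto ester F5 and triflated under non-chelating conditions (Tf2O, aqueous Me4NOH, toluene) to the (E)-enol triflate F6. Suzuki–Miyaura coupling of F6 with F4 (PdCl2(dppf), K3PO4, THF–H2O) should give the dienoate F7 with retention of alkene geometry, and reduction with iBu2AlH returns to the route at dienol 6.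

Third, step 20. What may go wrong is sluggish SN2 displacement at the β-branched C11 oxyphosphonium next to quaternary C10, so that the alcohol is recovered or consumed by the azodicarboxylate. The fallback makes the C–O bond by sulfonate displacement. From 30, MsCl and Et3N give the mesylate F8, and heating F8 with umbelliferone 31 and Cs2CO3 in DMF (80 °C) should give aryl ether 32, where the route is rejoined.

**Further compounds**

F1 | step 14 | methyl (2S,3R,6Z)-7-[(benzyloxy)methyl]-8-({[tert-butyl(dimethyl)silyl]oxy}methyl)-3-hydroxy-2,6-dimethyl-2-[(E)-2-(phenylsulfonyl)ethenyl]nona-6,8-dienoate | O[C@H](CC/C(C)=C(\COCc1ccccc1)C(=C)CO[Si](C)(C)C(C)(C)C)[C@](C)(/C=C/S(=O)(=O)c1ccccc1)C(=O)OC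
F2 | step 14 | methyl (2S,3R,6Z)-3-acetoxy-7-[(benzyloxy)methyl]-8-({[tert-butyl(dimethyl)silyl]oxy}methyl)-2,6-dimethyl-2-[(E)-2-(phenylsulfonyl)ethenyl]nona-6,8-dienoate | CC(=O)O[C@H](CC/C(C)=C(\COCc1ccccc1)C(=C)CO[Si](C)(C)C(C)(C)C)[C@](C)(/C=C/S(=O)(=O)c1ccccc1)C(=O)OC
F3 | step 14 | methyl (3R,4S,5S,6R,10R)-3-acetoxy-11-(benzyloxy)-12-{[tert-butyl(dimethyl)silyl]oxy}-6-(phenylsulfonyl)drim-8-en-14-oate | CC(C)(C)[Si](C)(C)OCC1=C(COCc2ccccc2)[C@]3(C)CC[C@@H](OC(C)=O)[C@@](C)(C(=O)OC)[C@H]3[C@H](S(=O)(=O)c2ccccc2)C1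
F4 | step 3 | tert-butyl(dimethyl){[2-(4,4,5,5-tetramethyl-1,3,2-dioxaborolan-2-yl)prop-2-en-1-yl]oxy}silane | C=C(CO[Si](C)(C)C(C)(C)C)B1OC(C)(C)C(C)(C)O1
F5 | step 3 | ethyl 4-(benzyloxy)-2-methyl-3-oxobutanoate | CCOC(=O)C(C)C(=O)COCc1ccccc1
F6 | step 3 | ethyl (2E)-4-(benzyloxy)-2-methyl-3-{[(trifluoromethyl)sulfonyl]oxy}but-2-enoate | CCOC(=O)/C(C)=C(\COCc1ccccc1)OS(=O)(=O)C(F)(F)F
F7 | step 3 | ethyl (2Z)-3-[(benzyloxy)methyl]-4-({[tert-butyl(dimethyl)silyl]oxy}methyl)-2-methylpenta-2,4-dienoate | CCOC(=O)/C(C)=C(\COCc1ccccc1)C(=C)CO[Si](C)(C)C(C)(C)C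
F8 | step 20 | (3R,4R,5S,9R,10R)-3,14-(isopropylidenedioxy)drim-8(12)-en-11-yl methanesulfonate | C=C1CC[C@@H]2[C@]3(C)COC(C)(C)O[C@@H]3CC[C@@]2(C)[C@@H]1COS(C)(=O)=O
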